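The hexamer, with rings lettered A (2,4,6-trihydroxyphenoxy end) to F (3,4,5-trihydroxyphenoxy end), is grown from ring A: each doubly flanked phenol is either arylated by an unhindered aryl halide or converted into the next pentaoxygenated ring. Ring E has oxygen on C1–C5 and hydrogen on C6. The key step builds it in one operation from dimethyl squarate (C2–C5) and the two ynol ether carbons attached to the C4 oxygen of ring D (C1 and C6), closing the ring through the C1–C2 bond and fixing every oxygen by connectivity. Its precursor is the 4-hydroxycyclobutenone formed by adding a lithium aryloxyacetylide, whose aryl group is ring D bearing rings A–C, to the squarate.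

Key step: step 12

Ring atom numbering: in rings B and D, C1 bears the oxygen to ring A or C and C4 the oxygen to ring C or E. In rings C and E, C1 bears the oxygen to ring B or D, C2 the oxygen to ring D or F, C3–C5 are oxygenated and C6 carries hydrogen.

Remark (assumption on the chemistry): the oxygen on C1 of ring D enters the key step as the finished ether to ring C, not as a removable ether, because that ether forms dependably only from the hindered C2 phenol of ring C and an unhindered ring D bromide; the C5 hydroxyls of rings C and E travel as isopropyl ethers and all other hydroxyls as methyl ethers, all cleaved together in the last step.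

Shorthand for aryl groups (full SMILES in the compound list):
- Ar(AB) = 2,6-dimethoxy-4-(2,4,6-trimethoxyphenoxy)phenyl
- Ar(ABC) = 6-[Ar(AB)-oxy]-2,3-dimethoxy-4-(propan-2-yloxy)phenyl
- Ar(ABCD) = 2,6-dimethoxy-4-[Ar(ABC)-oxy]phenyl
- Ar(ABCDE) = 6-[Ar(ABCD)-oxy]-2,3-dimethoxy-4-(propan-2-yloxy)phenyl

Step 1
Reactants: 1 4-bromo-2,6-dimethoxyphenol
Product: 2 2-(benzyloxy)-5-bromo-1,3-dimethoxybenzene
Conditions: BnBr, K2CO3, DMF, rt
Reagents that add atoms: benzyl bromide, BrCc1ccccc1
Why: Williamson etherification of the phenoxide with a benzylic bromide masks the hindered phenol of the ring B/ring D building block, and the aryl bromide is inert under these conditions.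

Step 2
Reactants: 3 2,4,6-trimethoxyphenol; 2 2-(benzyloxy)-5-bromo-1,3-dimethoxybenzene
Product: 4 2-(benzyloxy)-1,3-dimethoxy-5-(2,4,6-trimethoxyphenoxy)benzene
Conditions: CuI (10 mol%), picolinic acid (20 mol%), K3PO4, DMSO, 90 °C, Ar
Reagents that add atoms: none
Why: Ullmann diaryl ether synthesis with a copper/picolinate catalyst, a system suited to 2,6-disubstituted phenoxides, should join the hindered ring A phenol to the unhindered C–Br carbon of 2, whose benzyl ether prevents self-coupling.

Step 3
Reactants: 4 2-(benzyloxy)-1,3-dimethoxy-5-(2,4,6-trimethoxyphenoxy)benzene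
Product: 5 Ar(AB)–OH (2,6-dimethoxy-4-(2,4,6-trimethoxyphenoxy)phenol)
Conditions: H2 (1 atm), 10% Pd/C, EtOAc/MeOH, rt
Reagents that add atoms: none
Why: Hydrogenolysis of the aryl benzyl ether over palladium should free the C4 phenol of ring B while methyl and diaryl ethers stay intact.

Step 4
Reactants: 6 1,2,3,4-tetramethoxybenzene
Product: 7 1-bromo-2,3,4,5-tetramethoxybenzene
Conditions: NBS (1.0 equiv), MeCN, 0 °C to rt
Reagents that add atoms: N-bromosuccinimide, O=C1CCC(=O)N1Br
Why: Electrophilic aromatic bromination of the electron-rich arene should give a single monobromide because the two free ring positions are equivalent.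

Step 5
Reactants: 7 1-bromo-2,3,4,5-tetramethoxybenzene
Product: 8 5-bromo-2,3-dimethoxy-1,4-benzoquinone
Conditions: (NH4)2Ce(NO3)6, MeCN/H2O, 0 °C
Reagents that add atoms: water, O
Why: Oxidative demethylation of the para-related methoxy pair through the arene radical cation and attack of water is the standard route from tetramethoxyarenes to 2,3-dimethoxy-para-quinones.

Step 6
Reactants: 5 Ar(AB)–OH; 8 5-bromo-2,3-dimethoxy-1,4-benzoquinone
Product: 9 5-[Ar(AB)-oxy]-2,3-dimethoxy-1,4-benzoquinone
Conditions: K2CO3, MeCN, 0 °C to rt, Ar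
Reagents that add atoms: none
Why: Addition–elimination of the phenoxide at the bromine-bearing quinone carbon (vinylogous acyl substitution) should form the ring B O4–ring C C1 ether, with only O-arylation open because the ortho and para positions of the phenoxide are blocked; this conservative substitution is used for ring C so that the annulation risk stays in step 12.

Step 7
Reactants: 9 5-[Ar(AB)-oxy]-2,3-dimethoxy-1,4-benzoquinone
Product: 11 Ar(ABC)–OH (6-[Ar(AB)-oxy]-2,3-dimethoxy-4-(propan-2-yloxy)phenol), via ring C hydroquinone 10 (not isolated)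
Conditions: Na2S2O4, DMF/H2O, rt; then K2CO3, 2-bromopropane (1.5 equiv), 50 °C, one flask, Ar
Reagents that add atoms: 2-bromopropane, CC(C)Br
Why: Dithionite reduction gives the hydroquinone, and Williamson alkylation with a secondary bromide should occur at the C5 hydroxyl (one ortho substituent) far faster than at the C2 hydroxyl, which is flanked by a methoxy group and the bulky di-ortho-substituted aryloxy group.

Step 8
Reactants: 11 Ar(ABC)–OH; 2 2-(benzyloxy)-5-bromo-1,3-dimethoxybenzene
Product: 12 2-(benzyloxy)-1,3-dimethoxy-5-[Ar(ABC)-oxy]benzene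
Conditions: CuI (20 mol%), picolinic acid (40 mol%), K3PO4, DMSO, 100 °C, Ar
Reagents that add atoms: none
Why: Ullmann diaryl ether synthesis between the hindered C2 phenoxide of ring C and the unhindered bromide should form the C–D ether in its favourable polarity, the isopropyl ether being stable to the basic conditions.

Step 9
Reactants: 12 2-(benzyloxy)-1,3-dimethoxy-5-[Ar(ABC)-oxy]benzene
Product: 13 Ar(ABCD)–OH (2,6-dimethoxy-4-[Ar(ABC)-oxy]phenol)
Conditions: H2 (1 atm), 10% Pd/C, EtOAc/MeOH, rt
Reagents that add atoms: none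
Why: Hydrogenolysis of the only benzyl ether should free the C4 phenol of ring D and leave isopropyl, methyl and diaryl ethers untouched.

Step 10
Reactants: 13 Ar(ABCD)–OH; 14 trichloroethylene
Product: 15 Ar(ABCD) (E)-1,2-dichloroethenyl ether
Conditions: K2CO3, DMF, 70 °C
Reagents that add atoms: none
Why: Base converts trichloroethylene into dichloroacetylene in situ and anti addition of the phenoxide gives the (E)-dichlorovinyl ether, the standard entry to ynol ethers from phenols.

Step 11
Reactants: 15 Ar(ABCD) (E)-1,2-dichloroethenyl ether; 16 dimethyl squarate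
Product: 19 4-{[Ar(ABCD)-oxy]ethynyl}-4-hydroxy-2,3-dimethoxycyclobut-2-en-1-one (racemic), via chloroethynyl ether 17 (not isolated), via lithium aryloxyacetylide 18 (not isolated)
Conditions: n-BuLi (2.2 equiv), THF, −78 to −40 °C; then 16, −78 °C; aq NH4Cl, −78 °C
Reagents that add atoms: none
Why: Deprotonation and loss of LiCl give the chloroalkyne, chlorine–lithium exchange gives the acetylide, and 1,2-addition to one of the two equivalent carbonyl groups of the squarate gives the tertiary alcohol as a racemate whose carbinol center disappears in step 12.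

Step 12
Reactants: 19 4-{[Ar(ABCD)-oxy]ethynyl}-4-hydroxy-2,3-dimethoxycyclobut-2-en-1-one
Product: 21 5-[Ar(ABCD)-oxy]-2,3-dimethoxy-1,4-benzoquinone, via enynylketene 20 (not isolated)
Conditions: toluene (0.01 M), 110 °C, Ar
Reagents that add atoms: none
Why: Heating opens the cyclobutenone by conrotatory 4π electrocyclic ring opening in which the hydroxyl turns outward, so that ketene 20 carries the alkynyl group cis to the ketene unit. The ketene carbon then bonds to the distal, oxygen-bearing alkyne carbon to give a diradical (a ring σ radical at the former proximal alkyne carbon and a hydroxyphenoxyl), and transfer of the hydroxyl hydrogen to the ring radical delivers the quinone. The closest known reaction type is the Moore rearrangement of 4-alkynyl-4-hydroxycyclobutenones derived from squarate esters, established for alkyl-, aryl-, silyl- and alkoxy-substituted alkynes and applied here to an aryl ynol ether of the same class. Ring E is closed as a six-membered carbocycle by diradical cyclisation of the enynylketene, the new bond being C1–C2. No stereocenter is formed, and the racemic carbinol carbon of 19 ends as the C5 carbonyl carbon. The selectivity needed is six- over five-membered closure (quinone against alkylidenecyclopentenedione), which the oxygen substituent on the alkyne terminus should secure because it gives none of the stabilisation that aryl, silyl or ester groups lend to the exocyclic vinyl radical of the five-membered path, while the places of all five oxygens follow from connectivity.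

Step 13
Reactants: 21 5-[Ar(ABCD)-oxy]-2,3-dimethoxy-1,4-benzoquinone
Product: 23 Ar(ABCDE)–OH (6-[Ar(ABCD)-oxy]-2,3-dimethoxy-4-(propan-2-yloxy)phenol), via ring E hydroquinone 22 (not isolated)
Conditions: Na2S2O4, DMF/H2O, rt; then K2CO3, 2-bromopropane (1.5 equiv), 50 °C, one flask, Ar
Reagents that add atoms: 2-bromopropane, CC(C)Br
Why: As in step 7, reduction followed by Williamson alkylation should protect the C5 hydroxyl of ring E next to the ring hydrogen and leave the doubly flanked C2 hydroxyl free for arylation.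

Step 14
Reactants: 23 Ar(ABCDE)–OH; 24 5-iodo-1,2,3-trimethoxybenzene
Product: 25 Ar(ABCDE) 3,4,5-trimethoxyphenyl ether (fully protected hexamer: fourteen methyl and two isopropyl ethers)
Conditions: CuI (20 mol%), picolinic acid (40 mol%), K3PO4, DMSO, 90 °C, Ar
Reagents that add atoms: none
Why: Ullmann diaryl ether synthesis of the hindered C2 phenoxide of ring E with an unhindered aryl iodide should install ring F.

Step 15
Reactants: 25 Ar(ABCDE) 3,4,5-trimethoxyphenyl ether
Product: 26 target hexadecaphenol (CNP0114537.0)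
Conditions: BBr3 (excess), CH2Cl2, −78 °C to rt, Ar; then MeOH, H2O; isolation under Ar
Reagents that add atoms: none
Why: BBr3 cleaves alkyl aryl ethers by bromide attack at the alkyl carbon of the boron-complexed ether, so all fourteen methyl and both isopropyl ethers should fall while the five diaryl ethers, which offer no sp3 carbon, persist.

Compound list
1 | 4-bromo-2,6-dimethoxyphenol | COc1cc(Br)cc(OC)c1O | starting material
2 | 2-(benzyloxy)-5-bromo-1,3-dimethoxybenzene | COc1cc(Br)cc(OC)c1OCc1ccccc1 | intermediate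
3 | 2,4,6-trimethoxyphenol | COc1cc(OC)c(O)c(OC)c1 | starting material
4 | 2-(benzyloxy)-1,3-dimethoxy-5-(2,4,6-trimethoxyphenoxy)benzene | COc1cc(OC)c(Oc2cc(OC)c(OCc3ccccc3)c(OC)c2)c(OC)c1 | intermediate
5 | Ar(AB)–OH, 2,6-dimethoxy-4-(2,4,6-trimethoxyphenoxy)phenol | COc1cc(OC)c(Oc2cc(OC)c(O)c(OC)c2)c(OC)c1 | intermediate
6 | 1,2,3,4-tetramethoxybenzene | COc1ccc(OC)c(OC)c1OC | starting material
7 | 1-bromo-2,3,4,5-tetramethoxybenzene | COc1cc(Br)c(OC)c(OC)c1OC | intermediate
8 | 5-bromo-2,3-dimethoxy-1,4-benzoquinone | COC1=C(OC)C(=O)C(Br)=CC1=O | intermediate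
9 | 5-[Ar(AB)-oxy]-2,3-dimethoxy-1,4-benzoquinone (ring C quinone) | COC1=C(OC)C(=O)C(Oc2c(OC)cc(Oc3c(OC)cc(OC)cc3OC)cc2OC)=CC1=O | intermediate
10 | 5-[Ar(AB)-oxy]-2,3-dimethoxybenzene-1,4-diol (ring C hydroquinone) | COc1c(OC)c(O)c(Oc2c(OC)cc(Oc3c(OC)cc(OC)cc3OC)cc2OC)cc1O | intermediate (not isolated)
11 | Ar(ABC)–OH, 6-[Ar(AB)-oxy]-2,3-dimethoxy-4-(propan-2-yloxy)phenol | COc1c(OC)c(O)c(Oc2c(OC)cc(Oc3c(OC)cc(OC)cc3OC)cc2OC)cc1OC(C)C | intermediate
12 | 2-(benzyloxy)-1,3-dimethoxy-5-[Ar(ABC)-oxy]benzene | COc1c(OC)c(Oc2cc(OC)c(OCc3ccccc3)c(OC)c2)c(Oc2c(OC)cc(Oc3c(OC)cc(OC)cc3OC)cc2OC)cc1OC(C)C | intermediate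
13 | Ar(ABCD)–OH, 2,6-dimethoxy-4-[Ar(ABC)-oxy]phenol | COc1c(OC)c(Oc2cc(OC)c(O)c(OC)c2)c(Oc2c(OC)cc(Oc3c(OC)cc(OC)cc3OC)cc2OC)cc1OC(C)C | intermediate
14 | trichloroethylene | ClC=C(Cl)Cl | starting material
15 | Ar(ABCD) (E)-1,2-dichloroethenyl ether | COc1c(OC)c(Oc2cc(OC)c(O/C(Cl)=C\Cl)c(OC)c2)c(Oc2c(OC)cc(Oc3c(OC)cc(OC)cc3OC)cc2OC)cc1OC(C)C | intermediate
16 | dimethyl squarate (3,4-dimethoxycyclobut-3-ene-1,2-dione) | COC1=C(OC)C(=O)C1=O | starting material
17 | Ar(ABCD) chloroethynyl ether | COc1c(OC)c(Oc2cc(OC)c(OC#CCl)c(OC)c2)c(Oc2c(OC)cc(Oc3c(OC)cc(OC)cc3OC)cc2OC)cc1OC(C)C | intermediate (not isolated)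
18 | lithium [Ar(ABCD)-oxy]acetylide | COc1c(OC)c(Oc2cc(OC)c(OC#C[Li])c(OC)c2)c(Oc2c(OC)cc(Oc3c(OC)cc(OC)cc3OC)cc2OC)cc1OC(C)C | intermediate (not isolated)
19 | 4-{[Ar(ABCD)-oxy]ethynyl}-4-hydroxy-2,3-dimethoxycyclobut-2-en-1-one, racemic at C4 | COC1=C(OC)C(O)(C#COc2c(OC)cc(Oc3c(OC)c(OC)c(OC(C)C)cc3Oc3c(OC)cc(Oc4c(OC)cc(OC)cc4OC)cc3OC)cc2OC)C1=O | intermediate (key step precursor)
20 | (3Z)-4-hydroxy-2,3-dimethoxy-6-[Ar(ABCD)-oxy]hexa-1,3-dien-5-yn-1-one (enynylketene) | COC(=C=O)/C(OC)=C(/O)C#COc1c(OC)cc(Oc2c(OC)c(OC)c(OC(C)C)cc2Oc2c(OC)cc(Oc3c(OC)cc(OC)cc3OC)cc2OC)cc1OC | intermediate (not isolated)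
21 | 5-[Ar(ABCD)-oxy]-2,3-dimethoxy-1,4-benzoquinone (ring E quinone) | COC1=C(OC)C(=O)C(Oc2c(OC)cc(Oc3c(OC)c(OC)c(OC(C)C)cc3Oc3c(OC)cc(Oc4c(OC)cc(OC)cc4OC)cc3OC)cc2OC)=CC1=O | intermediate (key step product)
22 | 5-[Ar(ABCD)-oxy]-2,3-dimethoxybenzene-1,4-diol (ring E hydroquinone) | COc1c(OC)c(O)c(Oc2c(OC)cc(Oc3c(OC)c(OC)c(OC(C)C)cc3Oc3c(OC)cc(Oc4c(OC)cc(OC)cc4OC)cc3OC)cc2OC)cc1O | intermediate (not isolated)
23 | Ar(ABCDE)–OH, 6-[Ar(ABCD)-oxy]-2,3-dimethoxy-4-(propan-2-yloxy)phenol | COc1c(OC)c(O)c(Oc2c(OC)cc(Oc3c(OC)c(OC)c(OC(C)C)cc3Oc3c(OC)cc(Oc4c(OC)cc(OC)cc4OC)cc3OC)cc2OC)cc1OC(C)C | intermediate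
24 | 5-iodo-1,2,3-trimethoxybenzene | COc1cc(I)cc(OC)c1OC | starting material
25 | Ar(ABCDE) 3,4,5-trimethoxyphenyl ether (protected hexamer) | COc1c(OC)c(Oc2cc(OC)c(OC)c(OC)c2)c(Oc2c(OC)cc(Oc3c(OC)c(OC)c(OC(C)C)cc3Oc3c(OC)cc(Oc4c(OC)cc(OC)cc4OC)cc3OC)cc2OC)cc1OC(C)C | intermediate
26 | target: ring A 2,4,6-trihydroxyphenyl–O–C1 of ring B (3,5-dihydroxy)–C4–O–C1 of ring C (3,4,5-trihydroxy)–C2–O–C1 of ring D (3,5-dihydroxy)–C4–O–C1 of ring E (3,4,5-trihydroxy)–C2–O–ring F 3,4,5-trihydroxyphenyl; no stereocenters | Oc1cc(O)c(Oc2cc(O)c(Oc3cc(O)c(O)c(O)c3Oc3cc(O)c(Oc4cc(O)c(O)c(O)c4Oc4cc(O)c(O)c(O)c4)c(O)c3)c(O)c2)c(O)c1 | target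

Total step count: 15 steps.
Longest linear sequence: 13 steps (steps 1–3 and 6–15); steps 4 and 5 form a two-step side branch to bromoquinone 8.

Steps most likely to fail

Step 12. The enynylketene may close to the five-membered ring and give the alkylidenecyclopentenedione, may be captured intermolecularly, or the ynol ether may decompose before ring opening. The fallback drops the annulation and makes the same quinone by the substitution already used for ring C: phenol 13 and bromoquinone 8 (K2CO3, MeCN, 0 °C to rt, Ar) should give quinone 21 by addition–elimination of the phenoxide at the bromine-bearing carbon. The detour sets out from 13 and 8, bypasses compounds 15 to 20, and returns at 21; it makes no compound outside the list (F0).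

Step 8. With a phenoxide flanked on both sides and an electron-rich aryl bromide, C–O bond formation at copper may be slow, so that reduction of the bromide and oxidative degradation of the phenoxide at 100 °C take over. The fallback inverts the role of the ring D partner from electrophile to organoboron nucleophile and couples oxidatively at room temperature (Chan–Lam coupling). Bromide 2 is converted by bromine–lithium exchange (n-BuLi, THF, −78 °C), B(OiPr)3 and aqueous HCl into [4-(benzyloxy)-3,5-dimethoxyphenyl]boronic acid F1. F1 and phenol 11 with Cu(OAc)2 (20 mol%), pyridine and 4 Å molecular sieves in CH2Cl2 under O2 at rt should then give 12. The detour sets out from 2 and 11 and returns at 12.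

Step 15. Cleavage of sixteen ethers may stop at partly alkylated stages, and the pyrogallol-type rings C, E and F may oxidise in air during isolation of the free polyphenol, which cannot be purified on silica. The fallback is capture and release. After the BBr3 cleavage of 25 the crude polyphenol is not isolated but acetylated (Ac2O, pyridine, rt) to the hexadecaacetate of 26 F2, which should be stable and purifiable, so that incompletely cleaved material can be removed at this stage. Acid-catalysed methanolysis (HCl in degassed MeOH, rt, Ar) should then release 26 with only volatile by-products. The detour sets out from 25 and returns at 26.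

Further compounds
F0 | step 12 | none | none
F1 | step 8 | [4-(benzyloxy)-3,5-dimethoxyphenyl]boronic acid | COc1cc(B(O)O)cc(OC)c1OCc1ccccc1
F2 | step 15 | hexadecaacetate of 26 (all sixteen hydroxyls as acetates) | CC(=O)Oc1cc(OC(C)=O)c(Oc2cc(OC(C)=O)c(Oc3cc(OC(C)=O)c(OC(C)=O)c(OC(C)=O)c3Oc3cc(OC(C)=O)c(Oc4cc(OC(C)=O)c(OC(C)=O)c(OC(C)=O)c4Oc4cc(OC(C)=O)c(OC(C)=O)c(OC(C)=O)c4)c(OC(C)=O)c3)c(OC(C)=O)c2)c(OC(C)=O)c1
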